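**Retrosynthetic overview**
- The C7–CH2 bond is cut last: target ⇒ acetylated dihydrobenzofuran diol 22 + pyrone Mannich base 26 (pyrone 25 from 3-pentanone and malonyl dichloride).
- 22 ⇒ bis-MOM diene 19 (C5 acetyl by lithiation between the two MOM ethers) ⇒ ketone 18 (methylenation) ⇒ Weinreb amide 15 + homoprenyl Grignard ⇒ acid 13 ⇒ imide 11.
- Key disconnection C2–C3: in the dihydrofuran ring, C2 is bonded to the ring oxygen O1 and to the benzylic carbon C3. An aryloxyacetyl oxazolidinone enolate (future C2, tethered through O1) can therefore close onto the ortho CH2Cl (future C3); the (S)-benzyl auxiliary sets (2R).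
- Precursor 9 ⇒ 2,4,6-trihydroxybenzaldehyde (its chelated OH becomes O1, its formyl carbon becomes C3) + N-bromoacetyl oxazolidinone 5.
- Ring order: benzene ring from the starting material; dihydrofuran ring in step 6; pyrone ring made separately in step 14 and attached in step 16.

Key step: step 6

Remark: benzofuran numbering (O1, C2, C3, C3a, C4–C7, C7a) is used for all bicyclic compounds; MOM = methoxymethyl. The target stereocenter reads as (2R). The labile benzylic chloride 9 is assumed to be usable crude, without chromatography.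

**Step 1**
Reactants: 1 2,4,6-trihydroxybenzaldehyde
Product: 2 2-hydroxy-4,6-bis(methoxymethoxy)benzaldehyde
Conditions: MOMCl (2.2 equiv), i-Pr2NEt, CH2Cl2, 0 °C → rt
Reagents that add atoms: chloromethyl methyl ether (MOMCl), COCCl
Why: Base-mediated O-alkylation (MOM ether formation) of the para hydroxyl and one ortho hydroxyl; the remaining ortho hydroxyl is held in a hydrogen bond to the formyl oxygen and should stay free, which fixes the oxygen that becomes O1.

**Step 2**
Reactants: 3 (4S)-4-benzyl-1,3-oxazolidin-2-one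
Product: 5 (4S)-4-benzyl-3-(bromoacetyl)-1,3-oxazolidin-2-one, via lithium oxazolidinide 4 (not isolated)
Conditions: n-BuLi, THF, −78 °C; then BrCH2COBr, −78 → 0 °C
Reagents that add atoms: bromoacetyl bromide, BrCC(Br)=O
Why: N-acylation of the lithiated oxazolidinone with an acid bromide, which reacts far faster at the acyl carbon than at the alkyl bromide.

**Step 3**
Reactants: 2 2-hydroxy-4,6-bis(methoxymethoxy)benzaldehyde; 5 (4S)-4-benzyl-3-(bromoacetyl)-1,3-oxazolidin-2-one
Product: 6 (4S)-4-benzyl-3-{[2-formyl-3,5-bis(methoxymethoxy)phenoxy]acetyl}-1,3-oxazolidin-2-one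
Conditions: K2CO3 (1.1 equiv), MeCN, rt
Reagents that add atoms: none
Why: Williamson ether synthesis in which the phenoxide displaces the activated alpha-bromide; the weak base and room temperature should keep the imide from enolising onto the electron-rich, deactivated aldehyde.

**Step 4**
Reactants: 6 (4S)-4-benzyl-3-{[2-formyl-3,5-bis(methoxymethoxy)phenoxy]acetyl}-1,3-oxazolidin-2-one
Product: 7 (4S)-4-benzyl-3-{[2-(hydroxymethyl)-3,5-bis(methoxymethoxy)phenoxy]acetyl}-1,3-oxazolidin-2-one
Conditions: NaBH4 (0.5 equiv), THF–EtOH (10:1), −20 °C; pH 7 buffer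
Reagents that add atoms: none
Why: Chemoselective borohydride reduction, the aldehyde being reduced at low temperature much faster than the exocyclic imide carbonyl; no free phenol is left, so a quinone methide and over-reduction to a methyl group are not possible.

**Step 5**
Reactants: 7 (4S)-4-benzyl-3-{[2-(hydroxymethyl)-3,5-bis(methoxymethoxy)phenoxy]acetyl}-1,3-oxazolidin-2-one
Product: 9 (4S)-4-benzyl-3-{[2-(chloromethyl)-3,5-bis(methoxymethoxy)phenoxy]acetyl}-1,3-oxazolidin-2-one, via benzylic mesylate 8 (not isolated)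
Conditions: MsCl, 2,4,6-collidine, LiCl, DMF, 0 °C; cold extractive work-up, used crude at once
Reagents that add atoms: lithium chloride, [Li+].[Cl-]
Why: Collington–Meyers chlorination (mesylation, then chloride displacement of the very reactive benzylic mesylate) under buffered, non-acidic conditions that should spare the MOM ethers and the imide.

**Step 6**
Reactants: 9 (4S)-4-benzyl-3-{[2-(chloromethyl)-3,5-bis(methoxymethoxy)phenoxy]acetyl}-1,3-oxazolidin-2-one
Product: 11 (4S)-4-benzyl-3-{[(2R)-4,6-bis(methoxymethoxy)-2,3-dihydro-1-benzofuran-2-yl]carbonyl}-1,3-oxazolidin-2-one, via sodium Z-enolate 10 (not isolated)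
Conditions: NaN(SiMe3)2 (1.05 equiv), THF (0.01 M), −78 °C (→ −50 °C if needed); AcOH quench at −78 °C
Reagents that add atoms: none
Why: Proposed new method: NaN(SiMe3)2 removes the proton alpha to the imide carbonyl and gives the sodium-chelated Z-enolate 10, whose alpha carbon then displaces chloride from the ortho benzylic carbon (SN2) to form the C2–C3 bond. The closest known reaction type is the alkylation of sodium enolates of alkoxyacetyl and other N-acyl oxazolidinones with benzylic and allylic halides, used here in a ring-closing form on an aryloxyacetyl imide. The dihydrofuran ring closes in the 5-(enolexo)-exo-tet mode, which is geometrically favoured because the enolate double bond lies outside the forming ring and the O1–C2 bond can turn the enolate carbon over the benzylic carbon. The C2 stereocenter is controlled by the (S)-benzyl group of the auxiliary, which covers one face of the chelated Z-enolate so that the tethered electrophile bonds on the open face; by the same facial sense as the intermolecular alkylations this corresponds to (2R). The step needs C-alkylation in a five-membered closure in preference to O-alkylation (a seven-membered ring), to intermolecular alkylation and to loss of the oxazolidinone anion from the enolate as a ketene. The short O1 tether, the high SN2 reactivity of the electron-rich benzylic chloride, high dilution and −78 °C should secure this.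

**Step 7**
Reactants: 11 (4S)-4-benzyl-3-{[(2R)-4,6-bis(methoxymethoxy)-2,3-dihydro-1-benzofuran-2-yl]carbonyl}-1,3-oxazolidin-2-one
Product: 13 (2R)-4,6-bis(methoxymethoxy)-2,3-dihydro-1-benzofuran-2-carboxylic acid, via lithium peroxycarboxylate 12 (not isolated)
Conditions: LiOH, H2O2, THF–H2O, 0 °C; Na2SO3; then 1 M HCl to pH 3 at 0 °C
Reagents that add atoms: hydrogen peroxide, OO
Why: Auxiliary removal by lithium hydroperoxide, which attacks the exocyclic imide carbonyl selectively at 0 °C and should not epimerise C2; sulfite reduces the peroxy acid salt and the auxiliary is recovered.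

**Step 8**
Reactants: 13 (2R)-4,6-bis(methoxymethoxy)-2,3-dihydro-1-benzofuran-2-carboxylic acid
Product: 15 (2R)-N-methoxy-N-methyl-4,6-bis(methoxymethoxy)-2,3-dihydro-1-benzofuran-2-carboxamide, via acyl imidazolide 14 (not isolated)
Conditions: CDI, CH2Cl2, 0 °C → rt; then MeNH(OMe)·HCl, rt
Reagents that add atoms: N,O-dimethylhydroxylamine hydrochloride, CNOC.Cl
Why: Amide formation through the acyl imidazolide (carbonyldiimidazole activation), mild enough to leave the C2 stereocenter and the MOM ethers untouched.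

**Step 9**
Reactants: 15 (2R)-N-methoxy-N-methyl-4,6-bis(methoxymethoxy)-2,3-dihydro-1-benzofuran-2-carboxamide; 16 5-bromo-2-methylpent-2-ene
Product: 18 1-[(2R)-4,6-bis(methoxymethoxy)-2,3-dihydro-1-benzofuran-2-yl]-5-methylhex-4-en-1-one, via homoprenylmagnesium bromide 17 (not isolated)
Conditions: 16, Mg, THF, rt → 40 °C; then 15, THF, −20 → 0 °C; aq NH4Cl
Reagents that add atoms: none
Why: Weinreb ketone synthesis, in which the Grignard reagent adds once and the magnesium chelate keeps the carbonyl masked until work-up, so no tertiary alcohol forms and C2 is not enolised.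

**Step 10**
Reactants: 18 1-[(2R)-4,6-bis(methoxymethoxy)-2,3-dihydro-1-benzofuran-2-yl]-5-methylhex-4-en-1-one
Product: 19 (2R)-4,6-bis(methoxymethoxy)-2-(6-methylhepta-1,5-dien-2-yl)-2,3-dihydro-1-benzofuran
Conditions: Cp2TiMe2 (2.5 equiv), toluene–THF, 65 °C, dark
Reagents that add atoms: dimethyltitanocene Cp2TiMe2, C[Ti](C)(C1C=CC=C1)C1C=CC=C1
Why: Petasis methylenation, in which Cp2Ti=CH2 formed on heating turns the ketone into the 1,1-disubstituted alkene under non-basic conditions, so the acidic C2–H next to the carbonyl should not epimerise.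

**Step 11**
Reactants: 19 (2R)-4,6-bis(methoxymethoxy)-2-(6-methylhepta-1,5-dien-2-yl)-2,3-dihydro-1-benzofuran
Product: 21 1-[(2R)-4,6-bis(methoxymethoxy)-2-(6-methylhepta-1,5-dien-2-yl)-2,3-dihydro-1-benzofuran-5-yl]ethan-1-one, via C5 aryllithium 20 (not isolated)
Conditions: n-BuLi, TMEDA, THF, −20 → 0 °C; then MeC(O)N(OMe)Me, −78 → 0 °C; aq NH4Cl
Reagents that add atoms: N-methoxy-N-methylacetamide, CC(=O)N(C)OC
Why: Directed ortho-metalation at C5, the position flanked by both MOM ethers (cooperative lithium coordination), then acylation with a Weinreb amide, which stops at the ketone; C7 has only one MOM neighbour and should be metalated more slowly.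

**Step 12**
Reactants: 21 1-[(2R)-4,6-bis(methoxymethoxy)-2-(6-methylhepta-1,5-dien-2-yl)-2,3-dihydro-1-benzofuran-5-yl]ethan-1-one
Product: 22 1-[(2R)-4,6-dihydroxy-2-(6-methylhepta-1,5-dien-2-yl)-2,3-dihydro-1-benzofuran-5-yl]ethan-1-one
Conditions: HCl (cat., 1.25 M in MeOH), MeOH–THF, 0 °C → rt
Reagents that add atoms: none
Why: Acid-catalysed acetal exchange with methanol removes both MOM groups, each activated by the ortho acetyl group, under conditions mild enough for the two alkenes and the allylic C2–O1 bond.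

**Step 13**
Reactants: 23 3-pentanone
Product: 24 3-(trimethylsilyloxy)pent-2-ene (E/Z mixture)
Conditions: TMSOTf, Et3N, Et2O, 0 °C → rt
Reagents that add atoms: trimethylsilyl trifluoromethanesulfonate, C[Si](C)(C)OS(=O)(=O)C(F)(F)F
Why: Silyl enol ether formation by soft enolisation of a symmetrical ketone, for which only one regioisomer is possible.

**Step 14**
Reactants: 24 3-(trimethylsilyloxy)pent-2-ene
Product: 25 6-ethyl-4-hydroxy-5-methyl-2H-pyran-2-one
Conditions: ClC(O)CH2C(O)Cl, Et2O, −78 °C → rt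
Reagents that add atoms: malonyl dichloride, O=C(Cl)CC(=O)Cl
Why: C-acylation of the silyl enol ether by malonyl dichloride, then lactonisation through the enol oxygen onto the second acid chloride, a known route to 4-hydroxy-2-pyrones.

**Step 15**
Reactants: 25 6-ethyl-4-hydroxy-5-methyl-2H-pyran-2-one
Product: 26 3-[(dimethylamino)methyl]-6-ethyl-4-hydroxy-5-methyl-2H-pyran-2-one
Conditions: [Me2N=CH2]I (N,N-dimethylmethyleneiminium iodide), Et3N, MeCN, 0 °C → rt
Reagents that add atoms: N,N-dimethylmethyleneiminium iodide, C=[N+](C)C.[I-]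
Why: Mannich reaction in which the nucleophilic C3 of the 4-hydroxy-2-pyrone adds to the preformed iminium salt to give a storable Mannich base.

**Step 16**
Reactants: 22 1-[(2R)-4,6-dihydroxy-2-(6-methylhepta-1,5-dien-2-yl)-2,3-dihydro-1-benzofuran-5-yl]ethan-1-one; 26 3-[(dimethylamino)methyl]-6-ethyl-4-hydroxy-5-methyl-2H-pyran-2-one
Product: 28 3-{[(2R)-5-acetyl-4,6-dihydroxy-2-(6-methylhepta-1,5-dien-2-yl)-2,3-dihydro-1-benzofuran-7-yl]methyl}-6-ethyl-4-hydroxy-5-methyl-2H-pyran-2-one, via methylidene pyrandione 27 (not isolated)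
Conditions: 26 (1.5 equiv), 1,4-dioxane, 80 °C
Reagents that add atoms: none
Why: Thermal loss of dimethylamine from the Mannich base gives the methylidene dione 27, a strong Michael acceptor, which should be attacked by C7, the only free carbon of the acylphloroglucinol ring (conjugate addition, then re-aromatisation); no stereocenter is touched.

**Compound list**
1 | 2,4,6-trihydroxybenzaldehyde | O=Cc1c(O)cc(O)cc1O | starting material
2 | 2-hydroxy-4,6-bis(methoxymethoxy)benzaldehyde | O=Cc1c(O)cc(OCOC)cc1OCOC | intermediate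
3 | (4S)-4-benzyl-1,3-oxazolidin-2-one | O=C1N[C@@H](Cc2ccccc2)CO1 | starting material
4 | lithium (4S)-4-benzyl-2-oxo-1,3-oxazolidin-3-ide | [Li+].O=C1[N-][C@@H](Cc2ccccc2)CO1 | intermediate
5 | (4S)-4-benzyl-3-(bromoacetyl)-1,3-oxazolidin-2-one | O=C(CBr)N1C(=O)OC[C@@H]1Cc2ccccc2 | intermediate
6 | (4S)-4-benzyl-3-{[2-formyl-3,5-bis(methoxymethoxy)phenoxy]acetyl}-1,3-oxazolidin-2-one | O=Cc1c(OCOC)cc(OCOC)cc1OCC(=O)N2C(=O)OC[C@@H]2Cc3ccccc3 | intermediate
7 | (4S)-4-benzyl-3-{[2-(hydroxymethyl)-3,5-bis(methoxymethoxy)phenoxy]acetyl}-1,3-oxazolidin-2-one | OCc1c(OCOC)cc(OCOC)cc1OCC(=O)N2C(=O)OC[C@@H]2Cc3ccccc3 | intermediate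
8 | (4S)-4-benzyl-3-{[2-(methanesulfonyloxymethyl)-3,5-bis(methoxymethoxy)phenoxy]acetyl}-1,3-oxazolidin-2-one | CS(=O)(=O)OCc1c(OCOC)cc(OCOC)cc1OCC(=O)N2C(=O)OC[C@@H]2Cc3ccccc3 | intermediate
9 | (4S)-4-benzyl-3-{[2-(chloromethyl)-3,5-bis(methoxymethoxy)phenoxy]acetyl}-1,3-oxazolidin-2-one | ClCc1c(OCOC)cc(OCOC)cc1OCC(=O)N2C(=O)OC[C@@H]2Cc3ccccc3 | intermediate
10 | sodium (Z)-1-[(4S)-4-benzyl-2-oxo-1,3-oxazolidin-3-yl]-2-[2-(chloromethyl)-3,5-bis(methoxymethoxy)phenoxy]ethen-1-olate | ClCc1c(OCOC)cc(OCOC)cc1O/C=C(\[O-])N2C(=O)OC[C@@H]2Cc3ccccc3.[Na+] | intermediate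
11 | (4S)-4-benzyl-3-{[(2R)-4,6-bis(methoxymethoxy)-2,3-dihydro-1-benzofuran-2-yl]carbonyl}-1,3-oxazolidin-2-one | O=C(N3C(=O)OC[C@@H]3Cc4ccccc4)[C@H]1Cc2c(OCOC)cc(OCOC)cc2O1 | intermediate
12 | lithium (2R)-4,6-bis(methoxymethoxy)-2,3-dihydro-1-benzofuran-2-carboperoxoate | [Li+].[O-]OC(=O)[C@H]1Cc2c(OCOC)cc(OCOC)cc2O1 | intermediate
13 | (2R)-4,6-bis(methoxymethoxy)-2,3-dihydro-1-benzofuran-2-carboxylic acid | OC(=O)[C@H]1Cc2c(OCOC)cc(OCOC)cc2O1 | intermediate
14 | [(2R)-4,6-bis(methoxymethoxy)-2,3-dihydro-1-benzofuran-2-yl](1H-imidazol-1-yl)methanone | O=C(n3ccnc3)[C@H]1Cc2c(OCOC)cc(OCOC)cc2O1 | intermediate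
15 | (2R)-N-methoxy-N-methyl-4,6-bis(methoxymethoxy)-2,3-dihydro-1-benzofuran-2-carboxamide | CON(C)C(=O)[C@H]1Cc2c(OCOC)cc(OCOC)cc2O1 | intermediate
16 | 5-bromo-2-methylpent-2-ene | CC(C)=CCCBr | starting material
17 | (4-methylpent-3-en-1-yl)magnesium bromide | CC(C)=CCC[Mg]Br | intermediate
18 | 1-[(2R)-4,6-bis(methoxymethoxy)-2,3-dihydro-1-benzofuran-2-yl]-5-methylhex-4-en-1-one | CC(C)=CCCC(=O)[C@H]1Cc2c(OCOC)cc(OCOC)cc2O1 | intermediate
19 | (2R)-4,6-bis(methoxymethoxy)-2-(6-methylhepta-1,5-dien-2-yl)-2,3-dihydro-1-benzofuran | C=C(CCC=C(C)C)[C@H]1Cc2c(OCOC)cc(OCOC)cc2O1 | intermediate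
20 | [(2R)-4,6-bis(methoxymethoxy)-2-(6-methylhepta-1,5-dien-2-yl)-2,3-dihydro-1-benzofuran-5-yl]lithium | C=C(CCC=C(C)C)[C@H]1Cc2c(OCOC)c([Li])c(OCOC)cc2O1 | intermediate
21 | 1-[(2R)-4,6-bis(methoxymethoxy)-2-(6-methylhepta-1,5-dien-2-yl)-2,3-dihydro-1-benzofuran-5-yl]ethan-1-one | C=C(CCC=C(C)C)[C@H]1Cc2c(OCOC)c(C(C)=O)c(OCOC)cc2O1 | intermediate
22 | 1-[(2R)-4,6-dihydroxy-2-(6-methylhepta-1,5-dien-2-yl)-2,3-dihydro-1-benzofuran-5-yl]ethan-1-one | C=C(CCC=C(C)C)[C@H]1Cc2c(O)c(C(C)=O)c(O)cc2O1 | intermediate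
23 | 3-pentanone | CCC(=O)CC | starting material
24 | 3-(trimethylsilyloxy)pent-2-ene (E/Z mixture) | CC=C(CC)O[Si](C)(C)C | intermediate
25 | 6-ethyl-4-hydroxy-5-methyl-2H-pyran-2-one | CCc1oc(=O)cc(O)c1C | intermediate
26 | 3-[(dimethylamino)methyl]-6-ethyl-4-hydroxy-5-methyl-2H-pyran-2-one | CCc1oc(=O)c(CN(C)C)c(O)c1C | intermediate
27 | 6-ethyl-5-methyl-3-methylidene-2H-pyran-2,4(3H)-dione | CCC1=C(C)C(=O)C(=C)C(=O)O1 | intermediate
28 | 3-{[(2R)-5-acetyl-4,6-dihydroxy-2-(6-methylhepta-1,5-dien-2-yl)-2,3-dihydro-1-benzofuran-7-yl]methyl}-6-ethyl-4-hydroxy-5-methyl-2H-pyran-2-one | C=C(CCC=C(C)C)[C@H]1Cc2c(O)c(C(C)=O)c(O)c(Cc3c(O)c(C)c(CC)oc3=O)c2O1 | target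

**Step count**
Total: 16 steps. Longest linear sequence: 12 steps (steps 1, 3–12 and 16).

**Steps most likely to fail**

1. Step 6 (ring-closing enolate alkylation). The enolate may lose the oxazolidinone as a ketene or alkylate a second molecule before it cyclises. The tether may also force an approach geometry that erodes the facial selectivity seen in intermolecular alkylations. The fallback uses known chemistry, sets out from 2 and comes back at 11.
   - O-alkylation of 2 with methyl bromoacetate (K2CO3, DMF, rt) would give methyl [2-formyl-3,5-bis(methoxymethoxy)phenoxy]acetate F1.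
   - Heating F1 with K2CO3 or DBU in DMF at 100 °C should bring about intramolecular aldol condensation to methyl 4,6-bis(methoxymethoxy)-1-benzofuran-2-carboxylate F2.
   - Mg in MeOH should reduce the C2=C3 bond to racemic methyl 4,6-bis(methoxymethoxy)-2,3-dihydro-1-benzofuran-2-carboxylate F3.
   - LiOH in THF–H2O should give racemic 4,6-bis(methoxymethoxy)-2,3-dihydro-1-benzofuran-2-carboxylic acid F4.
   - PivCl and Et3N would convert F4 into the mixed pivalic anhydride F5, which acylates auxiliary 3 (LiCl, Et3N, THF).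
   - This gives 11 together with its (2S)-epimer F6; the two diastereomers are separated by chromatography or crystallisation and 11 re-enters at step 7.

2. Step 11 (lithiation–acetylation). Metalation may go to C7, between the 6-MOM ether and O1, instead of C5, or the base may attack the allylic C2–H. The fallback turns a C7 preference into a blocking step, sets out from 19 and comes back at 22.
   - The first metalation (n-BuLi, TMEDA) would give the C7 lithium compound F7, which is quenched with TMSCl to give the 7-trimethylsilyl compound F8.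
   - In F8 only C5 is free, so a second metalation should give the C5 lithium compound F9.
   - N-methoxy-N-methylacetamide should convert F9 into the 5-acetyl-7-trimethylsilyl compound F10.
   - HCl in MeOH, as in step 12, should remove both MOM groups and, by ipso-protonation of the electron-rich ring, the silyl group, to give 22.

3. Step 16 (methylene coupling). Self-condensation of the methylidene dione, or its reversible capture by dimethylamine, may outrun C–C bond formation at the flanked C7. The fallback reverses the roles of the partners, sets out from 22 and comes back at 28.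
   - N,N-dimethylmethyleneiminium iodide (CH2Cl2, rt) should aminomethylate C7, the only free ring carbon of 22, to give 1-[(2R)-7-[(dimethylamino)methyl]-4,6-dihydroxy-2-(6-methylhepta-1,5-dien-2-yl)-2,3-dihydro-1-benzofuran-5-yl]ethan-1-one F11.
   - Heating F11 with pyrone 25 in 1,4-dioxane at 90–100 °C should expel dimethylamine to form the ortho-quinone methide of the phloroglucinol ring, which C3 of the pyrone traps to give 28.

**Further compounds**
F1 | step 6 | methyl [2-formyl-3,5-bis(methoxymethoxy)phenoxy]acetate | COC(=O)COc1cc(OCOC)cc(OCOC)c1C=O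
F2 | step 6 | methyl 4,6-bis(methoxymethoxy)-1-benzofuran-2-carboxylate | COC(=O)c1cc2c(OCOC)cc(OCOC)cc2o1
F3 | step 6 | methyl 4,6-bis(methoxymethoxy)-2,3-dihydro-1-benzofuran-2-carboxylate (racemic) | COC(=O)C1Cc2c(OCOC)cc(OCOC)cc2O1
F4 | step 6 | 4,6-bis(methoxymethoxy)-2,3-dihydro-1-benzofuran-2-carboxylic acid (racemic) | OC(=O)C1Cc2c(OCOC)cc(OCOC)cc2O1
F5 | step 6 | 4,6-bis(methoxymethoxy)-2,3-dihydro-1-benzofuran-2-carboxylic pivalic anhydride (racemic) | CC(C)(C)C(=O)OC(=O)C1Cc2c(OCOC)cc(OCOC)cc2O1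
F6 | step 6 | (4S)-4-benzyl-3-{[(2S)-4,6-bis(methoxymethoxy)-2,3-dihydro-1-benzofuran-2-yl]carbonyl}-1,3-oxazolidin-2-one | O=C(N3C(=O)OC[C@@H]3Cc4ccccc4)[C@@H]1Cc2c(OCOC)cc(OCOC)cc2O1
F7 | step 11 | [(2R)-4,6-bis(methoxymethoxy)-2-(6-methylhepta-1,5-dien-2-yl)-2,3-dihydro-1-benzofuran-7-yl]lithium | C=C(CCC=C(C)C)[C@H]1Cc2c(OCOC)cc(OCOC)c([Li])c2O1
F8 | step 11 | [(2R)-4,6-bis(methoxymethoxy)-2-(6-methylhepta-1,5-dien-2-yl)-2,3-dihydro-1-benzofuran-7-yl]trimethylsilane | C=C(CCC=C(C)C)[C@H]1Cc2c(OCOC)cc(OCOC)c([Si](C)(C)C)c2O1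
F9 | step 11 | [(2R)-4,6-bis(methoxymethoxy)-2-(6-methylhepta-1,5-dien-2-yl)-7-(trimethylsilyl)-2,3-dihydro-1-benzofuran-5-yl]lithium | C=C(CCC=C(C)C)[C@H]1Cc2c(OCOC)c([Li])c(OCOC)c([Si](C)(C)C)c2O1
F10 | step 11 | 1-[(2R)-4,6-bis(methoxymethoxy)-2-(6-methylhepta-1,5-dien-2-yl)-7-(trimethylsilyl)-2,3-dihydro-1-benzofuran-5-yl]ethan-1-one | C=C(CCC=C(C)C)[C@H]1Cc2c(OCOC)c(C(C)=O)c(OCOC)c([Si](C)(C)C)c2O1
F11 | step 16 | 1-[(2R)-7-[(dimethylamino)methyl]-4,6-dihydroxy-2-(6-methylhepta-1,5-dien-2-yl)-2,3-dihydro-1-benzofuran-5-yl]ethan-1-one | C=C(CCC=C(C)C)[C@H]1Cc2c(O)c(C(C)=O)c(O)c(CN(C)C)c2O1
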